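I wanted to know how much faster target would form in this flask, at 20% conversion of the starting material, with more reagent or more free catalyst, and I had to answer from two runs.

in all of them: starting material 1.1 M; free catalyst 55 mM

| flask | reagent | remark |
|---|---|---|
| autumn | 1.1 M | the very flask that is asked about, followed so far |
| winter | 1.7 M | run made earlier |
| flask | 1.10 M |  |

autumn run (percent of the starting material charged)

| time / s | target / % | starting material / % |
|---|---|---|
| 10.0 | 0.6 | 55.7 |
| 12.0 | 1.5 | 52.0 |
| 20.0 | 2.3 | 38.0 |
| 30.0 | 3.7 | 28.8 |

winter run (percent of the starting material charged)

| time / min | target / % | starting material / % |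
|---|---|---|
| 0.417 | 3.5 | 33.2 |
| 0.833 | 7.6 | 19.0 |
| 1.33 | 10.2 | 11.0 |
| 1.50 | 10.0 | 9.9 |
| 2.00 | 11.1 | 6.3 |
| 2.50 | 11.0 | 5.0 |
| 3.00 | 12.2 | 4.7 |

(each reading ± 0.5 percentage points)

- percentages count the starting material that a species holds: one self-condensation product counts as two
- candidate steps: starting material + free catalyst -> free catalyst + open intermediate; free catalyst + open intermediate <-> catalyst intermediate; reagent + catalyst intermediate <-> free catalyst + target; 2 starting material -> self-condensation product
- no earlier run changes the charge of free catalyst; that part of a forecast is a guess

1. factor on the rate of making target when 20% of the starting material are converted if reagent is charged twice over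
2. factor on the rate when 20% of the starting material are converted if free catalyst is charged at 600 mM instead

I counted turns of the catalyst. Midway between its readings at 20.0 s and 30.0 s, the autumn run had made 0.600 of target per catalyst charged, which is its turnover count. At that same time, 25 s, the winter run had 1.55 times the reagent and a count of 0.700.

For doubled reagent I set a floor of 1, for a rate that ignores [reagent], and a ceiling of 2, for a rate proportional to it. The two counts gave a power of 0.354 in [reagent], so my figure was 1.28. I could not tighten the bracket, though, because the runs differed by 0.5 percentage points of target against a scatter of 0.5 points.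

No run changed the free catalyst. It stands on the forward side of the first two candidate steps, so I guessed a bracket from 10.9, the charge factor, to 119, its square.

The forecast gave 1.4 and 35, both inside these brackets: “Doubling therefore gives about 1.4, and early on perhaps more.”

    starting material + free catalyst → free catalyst + open intermediate (k = 0.130 L mol⁻¹ s⁻¹)
    free catalyst + open intermediate ⇌ catalyst intermediate (K = 1.90 L mol⁻¹, k = 1.50 L mol⁻¹ s⁻¹)
    reagent + catalyst intermediate ⇌ free catalyst + target (K = 0.590, k = 3.30 L mol⁻¹ s⁻¹)
    2 starting material → self-condensation product (k = 0.0310 L mol⁻¹ s⁻¹)

The flask gave 1.19 for reagent, below the forecast, and 19.3 for free catalyst, also below it and inside my bracket. The conversion asked about came at 0.0547 min, with target forming at 0.0681 M min⁻¹. Held from the start, that rate makes 0.0677 turnovers by then. The flask's count reached 2.15 at 4.00 min, and the winter run's last reading, at 3.00 min, stood at 2.44.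

The runs were computed for an exercise.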